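**Retrosynthetic overview**

- Feature: ring B is the acetyl ring (B1 C–CH2 bridge, B2 C–OH, B3 C–CH3, B4 C–OH, B5 C–acetyl, B6 C–OH) and ring A the butanoyl ring (round the ring in order: C–butanoyl, C–OH, C–CH3, C–OCH3, C–CH2 bridge, C–OH). The acetyl carbon B5 and the hydroxyl carbon B6 are neighbours, so this ortho-hydroxyaryl ketone is read as a B5≡B6 aryne that has taken up acetic acid across its C–O bond.
- Disconnections, backwards: four O-benzyl groups; then B6–O and B5–C(acetyl) together (aryne from B5-SiMe3/B6-OTf plus AcOH); then the silyl triflate from the ortho-bromophenol by retro-Brook shift with the ring A ketone masked as its silyl enol ether; then the bond from the bridge CH2 to B1 by Friedel–Crafts benzylation with the ring A benzylic alcohol.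
- Ring A comes from 2,4,6-trihydroxytoluene (C-butanoylation, O-methylation para to the ketone to aspidinol, formylation, benzylation, reduction); ring B from 3,5-dihydroxy-4-methylbenzoic acid (benzylation, acid to methyl ketone, Baeyer–Villiger to the phenol, bromination).
- No ring is formed in the route, both benzene rings are bought, and the target has no stereocenter; the acetyl group is placed under basic conditions, away from the acid that can exchange a methylene bridge between phloroglucinol rings.

Key step: step 14

Assumption: the silyl enol ether made in step 12 is drawn as the Z isomer expected for an aryl alkyl ketone; its geometry is erased in step 13 and has no bearing on the route.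

**Route**

Step 1
Reactants: 1 3,5-dihydroxy-4-methylbenzoic acid
Product: 2 benzyl 3,5-bis(benzyloxy)-4-methylbenzoate
Conditions: BnBr (3.5 equiv), K2CO3, DMF, 60 °C
Reagents that add atoms: benzyl bromide, BrCc1ccccc1
Why: Williamson etherification of both phenols with concurrent alkylation of the carboxylate should give the fully benzylated ester, the symmetric substrate leaving no regiochemical question.

Step 2
Reactants: 2 benzyl 3,5-bis(benzyloxy)-4-methylbenzoate
Product: 3 3,5-bis(benzyloxy)-N-methoxy-N,4-dimethylbenzamide
Conditions: MeNH(OMe)·HCl, i-PrMgCl, THF, −20 to 0 °C; then 1 M HCl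
Reagents that add atoms: N,O-dimethylhydroxylamine hydrochloride, Cl.CNOC
Why: Aminolysis of the ester by the chloromagnesium amide made in the flask (Weinreb amide formation) should proceed at low temperature without touching the aryl benzyl ethers.

Step 3
Reactants: 3 3,5-bis(benzyloxy)-N-methoxy-N,4-dimethylbenzamide
Product: 4 1-[3,5-bis(benzyloxy)-4-methylphenyl]ethan-1-one
Conditions: MeMgBr, THF, 0 °C; then 1 M HCl
Reagents that add atoms: methylmagnesium bromide, C[Mg]Br
Why: Weinreb ketone synthesis, in which the chelated tetrahedral magnesium adduct holds until work-up so that only one methyl group is added.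

Step 4
Reactants: 4 1-[3,5-bis(benzyloxy)-4-methylphenyl]ethan-1-one
Product: 6 3,5-bis(benzyloxy)-4-methylphenol, via aryl acetate 5 (not isolated)
Conditions: mCPBA, TFA (0.2 equiv), CH2Cl2, 0 °C to rt; then K2CO3 (cat.), MeOH, rt
Reagents that add atoms: 3-chloroperoxybenzoic acid, OOC(=O)c1cccc(Cl)c1
Why: Baeyer–Villiger oxidation, in which the aryl group migrates in preference to methyl, should give the aryl acetate, and base-catalysed methanolysis then frees a phenol with two equivalent open ortho positions.

Step 5
Reactants: 6 3,5-bis(benzyloxy)-4-methylphenol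
Product: 7 3,5-bis(benzyloxy)-2-bromo-4-methylphenol
Conditions: NBS (1.0 equiv), CH2Cl2, −78 to −20 °C
Reagents that add atoms: N-bromosuccinimide, O=C1CCC(=O)N1Br
Why: Electrophilic aromatic bromination occurs ortho to the free hydroxyl at one of two equivalent positions, and one equivalent of NBS at low temperature should stop at the monobromide because the first bromine deactivates the ring.

Step 6
Reactants: 8 2,4,6-trihydroxytoluene; 9 butanoyl chloride
Product: 10 1-(2,4,6-trihydroxy-3-methylphenyl)butan-1-one
Conditions: AlCl3 (3 equiv), PhNO2, rt to 50 °C; ice/HCl work-up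
Reagents that add atoms: none
Why: Friedel–Crafts C-acylation of the phloroglucinol nucleus at one of its two equivalent free carbons, the acyl group then deactivating the ring against a second acylation.

Step 7
Reactants: 10 1-(2,4,6-trihydroxy-3-methylphenyl)butan-1-one
Product: 11 1-(2,6-dihydroxy-4-methoxy-3-methylphenyl)butan-1-one (aspidinol)
Conditions: Me2SO4 (1.0 equiv), K2CO3 (1.0 equiv), acetone, rt
Reagents that add atoms: dimethyl sulfate, COS(=O)(=O)OC
Why: Williamson methylation with one equivalent of reagent should select the hydroxyl para to the carbonyl, the most acidic one and the only one not hydrogen-bonded to the ketone.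

Step 8
Reactants: 11 1-(2,6-dihydroxy-4-methoxy-3-methylphenyl)butan-1-one
Product: 13 3-butanoyl-2,4-dihydroxy-6-methoxy-5-methylbenzaldehyde, via iminium chloride 12 (not isolated)
Conditions: POCl3, DMF, EtOAc, 0 °C to rt; then H2O, 50 °C
Reagents that add atoms: N,N-dimethylformamide, CN(C)C=O; water, O
Why: Vilsmeier–Haack formylation attacks the only unsubstituted carbon of ring A, activated by two hydroxyls and the methoxy group, and hydrolysis of the iminium salt frees the aldehyde while the chelated ketone stays untouched at room temperature.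

Step 9
Reactants: 13 3-butanoyl-2,4-dihydroxy-6-methoxy-5-methylbenzaldehyde
Product: 14 2,4-bis(benzyloxy)-3-butanoyl-6-methoxy-5-methylbenzaldehyde
Conditions: BnBr (3 equiv), K2CO3, Bu4NI (cat.), DMF, 60 °C
Reagents that add atoms: benzyl bromide, BrCc1ccccc1
Why: Williamson etherification in a dipolar aprotic solvent at raised temperature should O-benzylate both chelated phenols, carbonate in DMF favouring oxygen over carbon alkylation.

Step 10
Reactants: 14 2,4-bis(benzyloxy)-3-butanoyl-6-methoxy-5-methylbenzaldehyde
Product: 15 1-[2,6-bis(benzyloxy)-3-(hydroxymethyl)-4-methoxy-5-methylphenyl]butan-1-one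
Conditions: NaBH4, MeOH–THF, −20 to 0 °C
Reagents that add atoms: none
Why: Chemoselective borohydride reduction, the aldehyde being reduced at low temperature much faster than the ketone, which is flanked by two benzyloxy groups and twisted out of the ring plane.

Step 11
Reactants: 7 3,5-bis(benzyloxy)-2-bromo-4-methylphenol; 15 1-[2,6-bis(benzyloxy)-3-(hydroxymethyl)-4-methoxy-5-methylphenyl]butan-1-one
Product: 16 1-[2,6-bis(benzyloxy)-3-{[2,4-bis(benzyloxy)-5-bromo-6-hydroxy-3-methylphenyl]methyl}-4-methoxy-5-methylphenyl]butan-1-one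
Conditions: Sc(OTf)3 (5 mol %), 4 Å MS, CH2Cl2, 0 °C to rt
Reagents that add atoms: none
Why: Friedel–Crafts benzylation, in which the Lewis acid ionizes the trialkoxy-stabilized benzylic alcohol and the cation is taken up by the only open nuclear carbon of phenol 7 (ortho to hydroxyl, ortho and para to benzyloxy); ring A has no free position and cannot oligomerize, and any O-benzylation is reversible under the conditions.

Step 12
Reactants: 16 the bromophenol diarylmethane
Product: 17 bis-silylated bromide: B6–OSiMe3 aryl ether and (Z)-trimethylsilyl enol ether C(OSiMe3)=CH–CH2CH3 of the ring A butanoyl group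
Conditions: TMSOTf (2.5 equiv), Et3N (4 equiv), CH2Cl2, 0 °C; concentrate, pentane, filter under argon
Reagents that add atoms: trimethylsilyl trifluoromethanesulfonate, C[Si](C)(C)OS(=O)(=O)C(F)(F)F
Why: Silyl triflate with amine base silylates the phenol and converts the ketone into its silyl enol ether (soft enolization), which places the silicon for the coming retro-Brook shift and masks the only carbonyl group against butyllithium.

Step 13
Reactants: 17 the bis-silylated bromide
Product: 21 3,5-bis(benzyloxy)-2-{[2,4-bis(benzyloxy)-3-butanoyl-6-methoxy-5-methylphenyl]methyl}-4-methyl-6-(trimethylsilyl)phenyl trifluoromethanesulfonate, via aryllithium 18 (not isolated), via lithium phenoxide 19 (not isolated), via aryl triflate silyl enol ether 20 (not isolated)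
Conditions: n-BuLi (1.1 equiv), THF, −78 °C; Tf2O (1.2 equiv), −78 °C; then AcOH, THF–H2O, rt
Reagents that add atoms: trifluoromethanesulfonic anhydride, O=S(=O)(OS(=O)(=O)C(F)(F)F)C(F)(F)F
Why: Bromine–lithium exchange gives the B5 aryllithium, whose neighbouring O-silyl group migrates to carbon (retro-Brook rearrangement, 1,3 O-to-C shift) to give the phenoxide, which is triflated in the same flask as in the usual preparation of ortho-silylaryl triflates, and dilute acetic acid then hydrolyses the silyl enol ether back to the ketone.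

Step 14
Reactants: 21 the ortho-silylaryl triflate; 22 acetic acid
Product: 25 1-[3-{[3-acetyl-4,6-bis(benzyloxy)-2-hydroxy-5-methylphenyl]methyl}-2,6-bis(benzyloxy)-4-methoxy-5-methylphenyl]butan-1-one, via aryne 23 (not isolated), via cesium aryl acetate 24 (not isolated)
Conditions: CsF (5 equiv), AcOH (1.5 equiv), THF, 125 °C, sealed tube
Reagents that add atoms: none
Why: Fluoride attacks the B5 silicon and the B6 triflate leaves, giving the B5≡B6 aryne; acetate (from AcOH and CsF) adds through oxygen to B6, and the aryl anion so formed on B5 attacks the adjacent ester carbonyl through a four-membered alkoxide that opens to the B6 phenoxide and the B5 methyl ketone. The closest known reaction is the fluoride-induced insertion of arynes into the carbon–oxygen bond of carboxylic acids, which gives ortho-hydroxyaryl ketones from simple silylaryl triflates under these conditions; here it is applied to an aryne whose four other ring positions are substituted. No ring is closed and no stereocenter is formed; the B6–O and B5–C(acetyl) bonds are made in one operation. The step needs oxygen to add at B6 and not at B5: the benzyloxy group on B4 withdraws inductively and stabilizes negative charge on B5, as in 3-alkoxyarynes, which are attacked at the carbon remote from the alkoxy group, and this should outweigh the steric effect of the bridge CH2 on B1. It also needs acyl transfer to outrun protonation of the aryl anion, which is why the acid is kept near stoichiometric, CsF is in excess and the mixture is heated. Ring A has no free position and its ketone should not be enolized by the buffered fluoride, so the acetyl group can only arrive on B5.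

Step 15
Reactants: 25 the tetrabenzyl ether
Product: 26 1-[3-[(3-acetyl-2,4,6-trihydroxy-5-methylphenyl)methyl]-2,6-dihydroxy-4-methoxy-5-methylphenyl]butan-1-one (target)
Conditions: H2 (1 atm), 10% Pd/C, EtOAc–MeOH, rt
Reagents that add atoms: none
Why: Catalytic hydrogenolysis of the four benzyl ethers under neutral conditions, in which the aryl ketones, the aryl methyl ether and the diarylmethane bridge are not expected to be reduced at atmospheric pressure.

**Compound list**

1 | 3,5-dihydroxy-4-methylbenzoic acid | Cc1c(O)cc(C(=O)O)cc1O | starting material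
2 | benzyl 3,5-bis(benzyloxy)-4-methylbenzoate | Cc1c(OCc2ccccc2)cc(C(=O)OCc2ccccc2)cc1OCc1ccccc1 | intermediate
3 | 3,5-bis(benzyloxy)-N-methoxy-N,4-dimethylbenzamide | CON(C)C(=O)c1cc(OCc2ccccc2)c(C)c(OCc2ccccc2)c1 | intermediate
4 | 1-[3,5-bis(benzyloxy)-4-methylphenyl]ethan-1-one | CC(=O)c1cc(OCc2ccccc2)c(C)c(OCc2ccccc2)c1 | intermediate
5 | 3,5-bis(benzyloxy)-4-methylphenyl acetate (not isolated) | CC(=O)Oc1cc(OCc2ccccc2)c(C)c(OCc2ccccc2)c1 | intermediate
6 | 3,5-bis(benzyloxy)-4-methylphenol | Cc1c(OCc2ccccc2)cc(O)cc1OCc1ccccc1 | intermediate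
7 | 3,5-bis(benzyloxy)-2-bromo-4-methylphenol | Cc1c(OCc2ccccc2)cc(O)c(Br)c1OCc1ccccc1 | intermediate
8 | 2,4,6-trihydroxytoluene | Cc1c(O)cc(O)cc1O | starting material
9 | butanoyl chloride | CCCC(Cl)=O | starting material
10 | 1-(2,4,6-trihydroxy-3-methylphenyl)butan-1-one | CCCC(=O)c1c(O)cc(O)c(C)c1O | intermediate
11 | 1-(2,6-dihydroxy-4-methoxy-3-methylphenyl)butan-1-one (aspidinol) | CCCC(=O)c1c(O)cc(OC)c(C)c1O | intermediate
12 | [(3-butanoyl-2,4-dihydroxy-6-methoxy-5-methylphenyl)methylidene]dimethylammonium chloride (not isolated) | CCCC(=O)c1c(O)c(C)c(OC)c(C=[N+](C)C)c1O.[Cl-] | intermediate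
13 | 3-butanoyl-2,4-dihydroxy-6-methoxy-5-methylbenzaldehyde | CCCC(=O)c1c(O)c(C)c(OC)c(C=O)c1O | intermediate
14 | 2,4-bis(benzyloxy)-3-butanoyl-6-methoxy-5-methylbenzaldehyde | CCCC(=O)c1c(OCc2ccccc2)c(C)c(OC)c(C=O)c1OCc1ccccc1 | intermediate
15 | 1-[2,6-bis(benzyloxy)-3-(hydroxymethyl)-4-methoxy-5-methylphenyl]butan-1-one | CCCC(=O)c1c(OCc2ccccc2)c(C)c(OC)c(CO)c1OCc1ccccc1 | intermediate
16 | 1-[2,6-bis(benzyloxy)-3-{[2,4-bis(benzyloxy)-5-bromo-6-hydroxy-3-methylphenyl]methyl}-4-methoxy-5-methylphenyl]butan-1-one | CCCC(=O)c1c(OCc2ccccc2)c(C)c(OC)c(Cc3c(OCc4ccccc4)c(C)c(OCc4ccccc4)c(Br)c3O)c1OCc1ccccc1 | intermediate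
17 | bis-silylated derivative of 16: trimethylsilyl aryl ether on the B6 oxygen and (Z)-trimethylsilyl enol ether C(OSiMe3)=CHCH2CH3 in place of the ring A butanoyl group | CC/C=C(\O[Si](C)(C)C)c1c(OCc2ccccc2)c(C)c(OC)c(Cc3c(OCc4ccccc4)c(C)c(OCc4ccccc4)c(Br)c3O[Si](C)(C)C)c1OCc1ccccc1 | intermediate
18 | B5-lithio analogue of 17 (lithium in place of bromine; not isolated) | CC/C=C(\O[Si](C)(C)C)c1c(OCc2ccccc2)c(C)c(OC)c(Cc3c(OCc4ccccc4)c(C)c(OCc4ccccc4)c([Li])c3O[Si](C)(C)C)c1OCc1ccccc1 | intermediate
19 | lithium B6-phenoxide with the trimethylsilyl group on B5 and the ring A silyl enol ether intact (not isolated) | CC/C=C(\O[Si](C)(C)C)c1c(OCc2ccccc2)c(C)c(OC)c(Cc3c(OCc4ccccc4)c(C)c(OCc4ccccc4)c([Si](C)(C)C)c3[O-])c1OCc1ccccc1.[Li+] | intermediate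
20 | B6 triflate with B5 trimethylsilyl and the ring A silyl enol ether intact (not isolated) | CC/C=C(\O[Si](C)(C)C)c1c(OCc2ccccc2)c(C)c(OC)c(Cc3c(OCc4ccccc4)c(C)c(OCc4ccccc4)c([Si](C)(C)C)c3OS(=O)(=O)C(F)(F)F)c1OCc1ccccc1 | intermediate
21 | 3,5-bis(benzyloxy)-2-{[2,4-bis(benzyloxy)-3-butanoyl-6-methoxy-5-methylphenyl]methyl}-4-methyl-6-(trimethylsilyl)phenyl trifluoromethanesulfonate | CCCC(=O)c1c(OCc2ccccc2)c(C)c(OC)c(Cc3c(OCc4ccccc4)c(C)c(OCc4ccccc4)c([Si](C)(C)C)c3OS(=O)(=O)C(F)(F)F)c1OCc1ccccc1 | intermediate
22 | acetic acid | CC(=O)O | starting material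
23 | B5≡B6 aryne of the tetrabenzyl diarylmethane (not isolated) | CCCC(=O)c1c(OCc2ccccc2)c(C)c(OC)c(CC3=C(OCc4ccccc4)C(C)=C(OCc4ccccc4)C#C3)c1OCc1ccccc1 | intermediate
24 | B6 acetate carrying cesium on B5 (not isolated) | CCCC(=O)c1c(OCc2ccccc2)c(C)c(OC)c(Cc3c(OCc4ccccc4)c(C)c(OCc4ccccc4)c([Cs])c3OC(C)=O)c1OCc1ccccc1 | intermediate
25 | 1-[3-{[3-acetyl-4,6-bis(benzyloxy)-2-hydroxy-5-methylphenyl]methyl}-2,6-bis(benzyloxy)-4-methoxy-5-methylphenyl]butan-1-one | CCCC(=O)c1c(OCc2ccccc2)c(C)c(OC)c(Cc3c(OCc4ccccc4)c(C)c(OCc4ccccc4)c(C(C)=O)c3O)c1OCc1ccccc1 | intermediate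
26 | 1-[3-[(3-acetyl-2,4,6-trihydroxy-5-methylphenyl)methyl]-2,6-dihydroxy-4-methoxy-5-methylphenyl]butan-1-one | CCCC(=O)c1c(O)c(C)c(OC)c(Cc2c(O)c(C)c(O)c(C(C)=O)c2O)c1O | target

**Count and risks**

Total step count: 15. Longest linear sequence: 10 steps (steps 1–5 or 6–10, then 11–15).

Steps most likely to fail:

Step 14. The aryl anion on B5 may be protonated before it reaches the ester carbonyl, which leaves a B6 acetate without the acyl group on carbon. Acetate may also add with the reverse orientation, or an ether oxygen of ring A may capture the aryne across the bridge and lose its alkyl group. The fallback brings in the acetyl group by electrophilic acylation after deprotection, without an aryne, and sets out from 16. Hydrogenolysis with hydrogen over Pd/C in EtOAc–MeOH with Et3N should remove the four benzyl groups and the bromine and give 1-[2,6-dihydroxy-4-methoxy-3-methyl-5-[(2,4,6-trihydroxy-3-methylphenyl)methyl]phenyl]butan-1-one F1, whose only unsubstituted ring carbon is B5. Houben–Hoesch reaction with MeCN, ZnCl2 and HCl in Et2O at 0 °C should then give the B5 ketiminium chloride F2, and warm water hydrolyses it to the target, so the fallback comes back to the route at 26. The acid exposes the methylene bridge to exchange, which is why this is the reserve and not the plan.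

Step 13. Butyllithium may attack the silyl enol ether or a benzylic position, the aryllithium may be protonated before the silyl group migrates (bromine lost without silylation), the hindered phenoxide may be triflated incompletely, or the silyl group may be lost during the acidic unmasking. The fallback puts silicon on ring B before the rings are joined, so that no organolithium meets the ketone, and sets out from 7 and 15. Silylation of 7 with (Me3Si)2NH gives [3,5-bis(benzyloxy)-2-bromo-4-methylphenoxy]trimethylsilane F3, and n-BuLi in THF at −78 °C followed by aqueous NH4Cl should give 3,5-bis(benzyloxy)-4-methyl-2-(trimethylsilyl)phenol F4. Alcohol 15 is converted with PBr3 in Et2O at 0 °C into 1-[2,6-bis(benzyloxy)-3-(bromomethyl)-4-methoxy-5-methylphenyl]butan-1-one F5. The sodium phenoxide of F4 (NaH, toluene) is then C-benzylated by F5 at its one free ortho carbon to give the silylphenol diarylmethane F6, and Tf2O with pyridine in CH2Cl2 converts F6 into the triflate, so the fallback comes back to the route at 21.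

Step 11. The benzylation is reversible under acid, so the bridge may be cleaved again or exchanged, the reaction may stall at the O-benzyl stage, or the Lewis acid may remove benzyl ethers. The fallback forms the bond by addition of a phenoxide to the aldehyde and sets out from 7 and 14. The bromomagnesium phenoxide of 7 (EtMgBr, toluene, rt) should add through its free ortho carbon to aldehyde 14 and give the racemic carbinol 1-[2,6-bis(benzyloxy)-3-{[2,4-bis(benzyloxy)-5-bromo-6-hydroxy-3-methylphenyl](hydroxy)methyl}-4-methoxy-5-methylphenyl]butan-1-one F7. Ionic hydrogenation with Et3SiH and TFA in CH2Cl2 at −20 °C then removes the carbinol oxygen, so the fallback comes back to the route at 16.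

**Further compounds**

F1 | step 14 | 1-[2,6-dihydroxy-4-methoxy-3-methyl-5-[(2,4,6-trihydroxy-3-methylphenyl)methyl]phenyl]butan-1-one | CCCC(=O)c1c(O)c(C)c(OC)c(Cc2c(O)c(C)c(O)cc2O)c1O
F2 | step 14 | B5 ketiminium chloride of the deprotected dimer | CCCC(=O)c1c(O)c(C)c(OC)c(Cc2c(O)c(C)c(O)c(C(C)=[NH2+])c2O)c1O.[Cl-]
F3 | step 13 | [3,5-bis(benzyloxy)-2-bromo-4-methylphenoxy]trimethylsilane | Cc1c(OCc2ccccc2)cc(O[Si](C)(C)C)c(Br)c1OCc1ccccc1
F4 | step 13 | 3,5-bis(benzyloxy)-4-methyl-2-(trimethylsilyl)phenol | Cc1c(OCc2ccccc2)cc(O)c([Si](C)(C)C)c1OCc1ccccc1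
F5 | step 13 | 1-[2,6-bis(benzyloxy)-3-(bromomethyl)-4-methoxy-5-methylphenyl]butan-1-one | CCCC(=O)c1c(OCc2ccccc2)c(C)c(OC)c(CBr)c1OCc1ccccc1
F6 | step 13 | 1-[2,6-bis(benzyloxy)-3-{[2,4-bis(benzyloxy)-6-hydroxy-3-methyl-5-(trimethylsilyl)phenyl]methyl}-4-methoxy-5-methylphenyl]butan-1-one | CCCC(=O)c1c(OCc2ccccc2)c(C)c(OC)c(Cc3c(OCc4ccccc4)c(C)c(OCc4ccccc4)c([Si](C)(C)C)c3O)c1OCc1ccccc1
F7 | step 11 | 1-[2,6-bis(benzyloxy)-3-{[2,4-bis(benzyloxy)-5-bromo-6-hydroxy-3-methylphenyl](hydroxy)methyl}-4-methoxy-5-methylphenyl]butan-1-one (racemic) | CCCC(=O)c1c(OCc2ccccc2)c(C)c(OC)c(C(O)c3c(OCc4ccccc4)c(C)c(OCc4ccccc4)c(Br)c3O)c1OCc1ccccc1
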